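I watched one ratio.

| flask | D | J | G | temperature | remark | time | volume of the second phase over the first |
|---|---|---|---|---|---|---|---|
| Monday's | 1 M | 1.3 M | 0.20 M | 80 °C | the very flask that is asked about, followed so far |  |  |
| flask | 1.0 M | 1.30 M | 0.200 M | 80 °C |  | 8.0 min | 2.0 |

Monday's run (percent of the D charged)

| time / min | L / % | D / % |
|---|---|---|
| 0.667 | 6.0 | 71.3 |
| 1.33 | 12.4 | 50.2 |
| 2.50 | 19.3 | 34.2 |
| 4.00 | 20.8 | 23.9 |
| 8.00 | 19.7 | 15.0 |

(each reading ± 1 percentage point)

- in the second phase: J; everything else is in the first
- charges count per volume of the first phase; a concentration in a rate is the amount of a species over the volume of its own phase; every rate counts per litre of the first phase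
- L that was removed still counts
- the earlier runs hold the two phases in the same ratio of volumes as the flask asked about
- additions bring no volume worth counting
- the earlier runs do not show what temperature does; that part of a forecast is a guess

- larch: at 8.0 min add D, 50.0% of the amount charged, then wait 2.5 min
- elm: change nothing and wait 2.5 min more
- oak: at 8.0 min take out 90% of the L then present, then wait 2.5 min
- maple: at 8.0 min raise the temperature by 25 K, then wait 2.5 min

- L, in percent of the D first charged, at 8.0 min
- the remedy with the largest gain of L, or "none" below 2 percentage points (larch / elm / oak / maple / none)
- L present, with what was taken out counted in, in percent of the D first charged, after larch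
- L present, with what was taken out counted in, in percent of the D first charged, after maple

In Monday's run L rose and sagged while D kept falling, so I took L as made from D and lost again. Monday's highest L reading came at 4.00 min, where cD/cL read 1.15. That L reading stood 1.1 percentage points above the one at 8.00 min, against a scatter of 1 point, so the top of L need not lie at that reading, and I put it between the two. I carried the ratio halfway between theirs, 0.955, as the crossing ratio, the cD/cL at which L stops rising, the maximum of an intermediate; it is a rough reading, and I took L to gain well above it and to lose well below it.

Monday's last reading gave 0.761, lower than the crossing ratio, so I expected elm to lose L. Larch lifts the ratio to 3.30 and oak to 7.61, so I expected both to gain. But larch leaves 4.33 times the D to make L from, so I put larch ahead of oak, where the forecast differs. The crossing ratio was read at 80 °C, and the readings don't say where maple moves it.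

The forecast gave 19.8% (18.7% to 20.9%) now, 22% after larch and 11% after maple (6% to 18%), and chose oak: “Oak is best, though this is a mechanistic inference, not something the runs tested.”

The flask gave 19.6% now, 26.0% after larch and 29.0% after maple. The best remedy was maple, gaining 9.4 points, against 6.4 points for larch, 2.9 points for oak and −0.75 points for elm.

    Z + L → X (k = 0.00430 M⁻¹ s⁻¹, Ea = 54.0 kJ mol⁻¹)
    Z ⇌ J, rate k2*([Z] - [J]/K2) per volume of the first phase (partition coefficient = 0.580, kL = 0.0520 s⁻¹)
    D ⇌ Q (K = 1.80, k = 0.00470 s⁻¹, Ea = 87.0 kJ mol⁻¹, ΔH = −65.0 kJ mol⁻¹)
    D + G → E (k = 0.0120 M⁻¹ s⁻¹, Ea = 79.0 kJ mol⁻¹)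
    D + Z → L (k = 0.00490 M⁻¹ s⁻¹, Ea = 78.0 kJ mol⁻¹)
    (constants at 80 °C)

In the flask at 8.00 min, L was made at 0.857 of the rate at which it was used up, each step taken net, with cD/cL at 0.752, below the crossing ratio. That same flask held 33.8% as Q, more than its 14.7% of D. The neighbouring flask with 0.80 M of G, at the same temperature, stood lower still at 0.505, so the ratio puts its L past the top, and that flask held 10.9% of L.

(The readings stem from a simulated flask from invented constants, and the scatter is random.)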